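Numbering: unit A is the 4,7-dimethoxy-5-methylcoumarin bonded through C8. Unit B (primed) is the 7-hydroxy-4-methoxy-5-methylcoumarin bonded through C6'.
Cuts, in order: O1–C2 and C2–C3 of both pyranones (back to two ortho-hydroxyacetophenones plus diethyl carbonate), then C4a'–C4' (the acetyl group on ring B), then C5–C6 and C7–C8 of benzene ring A.
Feature behind the last cut: C5(CH3), C4a(COCH3), C8a(O) and C8(aryl) sit side by side in ring A exactly as C6, C5, C4 and C3 do in a 5-acetyl-3-aryl-4-methoxy-6-methyl-2-pyrone. The two atoms left over, C6(H) and C7(OCH3), are the two carbons of 1,1-dimethoxyethene.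
The pyrone divides into acetylacetone and an arylmalonic acid. Its aryl–CH bond (the later C8–C6' axis) comes from malonate arylation of brominated orcinol dibenzyl ether.
Forward order of rings: benzene ring B (bought as orcinol), 2-pyrone (step 5), benzene ring A from the pyrone (step 7), both pyranones together (step 10).
Stereochemistry: the target has no stereocentre, and its only stereo element, the hindered biaryl axis, forms without control.

Key step: step 7

Assumption: the target SMILES fixes no configuration at the C8–C6' axis, so the racemic mixture of atropisomers is taken as the target.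

Step 1
Reactants: 1 orcinol (5-methylbenzene-1,3-diol)
Product: 2 1,3-bis(benzyloxy)-5-methylbenzene
Conditions: BnBr (2.3 equiv), K2CO3, DMF, 60 °C
Reagents that add atoms: benzyl bromide, BrCc1ccccc1
Why: Williamson ether synthesis on both phenols installs a group that should withstand base, heat and palladium coupling and can be removed at the end by hydrogenolysis.

Step 2
Reactants: 2 1,3-bis(benzyloxy)-5-methylbenzene
Product: 3 1,5-bis(benzyloxy)-2-bromo-3-methylbenzene
Conditions: NBS (1.0 equiv), MeCN, 0 °C
Reagents that add atoms: N-bromosuccinimide, O=C1CCC(=O)N1Br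
Why: Electrophilic aromatic bromination of orcinol diethers goes para to one alkoxy group and next to the methyl group, because the site between the two ethers is more shielded.

Step 3
Reactants: 3 1,5-bis(benzyloxy)-2-bromo-3-methylbenzene; 4 diethyl malonate
Product: 5 diethyl 2-[2,4-bis(benzyloxy)-6-methylphenyl]propanedioate
Conditions: Pd(dba)2 (3 mol %), P(t-Bu)3·HBF4 (6 mol %), K3PO4, toluene, 90 °C
Reagents that add atoms: none
Why: Palladium-catalysed alpha-arylation of malonates (Buchwald–Hartwig type) with a bulky trialkylphosphine accepts electron-rich aryl bromides with two ortho substituents, since crowding at the metal speeds the C–C reductive elimination.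

Step 4
Reactants: 5 diethyl 2-[2,4-bis(benzyloxy)-6-methylphenyl]propanedioate
Product: 6 2-[2,4-bis(benzyloxy)-6-methylphenyl]propanedioic acid
Conditions: KOH, EtOH–H2O, 50 °C; then 1 M HCl, 0 °C
Reagents that add atoms: potassium hydroxide, [K+].[OH-]
Why: Ester saponification gives the stable dicarboxylate, and cold acidification with low-temperature drying should keep the free arylmalonic acid from decarboxylating.

Step 5
Reactants: 6 2-[2,4-bis(benzyloxy)-6-methylphenyl]propanedioic acid; 7 acetylacetone (pentane-2,4-dione)
Product: 10 5-acetyl-3-[2,4-bis(benzyloxy)-6-methylphenyl]-4-hydroxy-6-methyl-2H-pyran-2-one, via arylmalonyl dichloride 8 (not isolated), via (chlorocarbonyl)ketene 9 (not isolated)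
Conditions: (COCl)2 (2.5 equiv), cat. DMF, toluene, 0 to 70 °C, evaporate; then 7 (1.1 equiv), toluene, 110 °C
Reagents that add atoms: oxalyl chloride, O=C(Cl)C(=O)Cl (its chlorine stays only in 8 and 9)
Why: Acid chloride formation, thermal loss of HCl to the (chlorocarbonyl)arylketene, and cyclocondensation with a 1,3-diketone (acylation at the central carbon, lactone closure through the enol oxygen) is the established route to 5-acyl-3-aryl-4-hydroxy-2-pyrones, including aryl groups with two ortho substituents.

Step 6
Reactants: 10 5-acetyl-3-[2,4-bis(benzyloxy)-6-methylphenyl]-4-hydroxy-6-methyl-2H-pyran-2-one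
Product: 11 5-acetyl-3-[2,4-bis(benzyloxy)-6-methylphenyl]-4-methoxy-6-methyl-2H-pyran-2-one
Conditions: Me2SO4 (1.3 equiv), K2CO3, acetone, reflux
Reagents that add atoms: dimethyl sulfate, COS(=O)(=O)OC
Why: O-alkylation of the vinylogous acid with a hard methylating agent normally gives the 4-methoxy-2-pyrone, and C-alkylation is disfavoured because C3 already bears the bulky aryl group.

Step 7
Reactants: 11 5-acetyl-3-[2,4-bis(benzyloxy)-6-methylphenyl]-4-methoxy-6-methyl-2H-pyran-2-one; 12 1,1-dimethoxyethene
Product: 15 1-{3-[2,4-bis(benzyloxy)-6-methylphenyl]-2,4-dimethoxy-6-methylphenyl}ethanone, via bridged lactone 13 (not isolated), via trimethoxycyclohexadiene 14 (not isolated)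
Conditions: 12 (10 equiv), mesitylene, sealed tube, 140 °C
Reagents that add atoms: none
Why: The CH2 end of 12 bonds to pyrone C6 and its acetal carbon to pyrone C3 in an inverse-electron-demand [4+2] cycloaddition, either asynchronous and concerted or through a dienolate/dimethoxycarbenium zwitterion, giving the 2-oxabicyclo[2.2.2]octenone 13. At this temperature 13 expels CO2 by a retro-[4+2] step to give diene 14, which loses methanol to become aromatic, so two irreversible losses pull the sequence forward. The closest known reaction type is the Diels–Alder/decarboxylation/elimination cascade of ester- or acyl-bearing 2-pyrones with 1,1-dimethoxyethene, which gives anisoles. The single ring closed, benzene ring A, arises by intermolecular cycloaddition that forms C5–C6 and C7–C8 (coumarin numbering) in one operation, not by cyclisation of a chain and not by aryl–aryl coupling. The two bridgehead stereocentres of 13 are tied to each other by the bicycle and disappear with CO2, so no stereocentre survives and the axis forms as a racemate. The step needs regioselectivity and preference for the carbon diene over the acetyl enone acting as a 1-oxadiene: C6 is the beta carbon of the enone and the delta carbon of the lactone carbonyl, hence the best acceptor for the nucleophilic CH2, which places the surviving methoxy group at C7 next to C8, and an oxadiene adduct would be a cyclic orthoester able to revert while the carbon adduct is drained by CO2 loss.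

Step 8
Reactants: 15 1-{3-[2,4-bis(benzyloxy)-6-methylphenyl]-2,4-dimethoxy-6-methylphenyl}ethanone
Product: 16 1-{3-[3-acetyl-4,6-bis(benzyloxy)-2-methylphenyl]-2,4-dimethoxy-6-methylphenyl}ethanone
Conditions: AcOH (3 equiv), (CF3CO)2O (4 equiv), CH2Cl2, 0 °C to rt
Reagents that add atoms: acetic acid, CC(=O)O
Why: Friedel–Crafts acylation by acetyl trifluoroacetate formed in situ needs no metal Lewis acid, so the benzyl ethers should stay; ring B is far more electron-rich than the carbonyl-bearing ring A, and within ring B the site between OBn and CH3 (para to the other OBn) is favoured over the site flanked by two ethers, as in step 2.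

Step 9
Reactants: 16 1-{3-[3-acetyl-4,6-bis(benzyloxy)-2-methylphenyl]-2,4-dimethoxy-6-methylphenyl}ethanone
Product: 17 1-{3-[3-acetyl-6-(benzyloxy)-4-hydroxy-2-methylphenyl]-2-hydroxy-4-methoxy-6-methylphenyl}ethanone
Conditions: BCl3 (2.2 equiv, 1 M in CH2Cl2), CH2Cl2, −78 to −20 °C; then MeOH–H2O
Reagents that add atoms: none
Why: In this chelation-directed ether cleavage each BCl3 binds an acetyl oxygen and the neighbouring ether oxygen, chloride removes the methyl (ring A) or benzyl (ring B) group, and boron then rests as a weakly acidic six-membered dichloroboron chelate, so with two equivalents at low temperature the C7 methyl ether and the C7' benzyl ether, which have no carbonyl neighbour, should remain.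

Step 10
Reactants: 17 1-{3-[3-acetyl-6-(benzyloxy)-4-hydroxy-2-methylphenyl]-2-hydroxy-4-methoxy-6-methylphenyl}ethanone
Product: 18 8-[7-(benzyloxy)-4-hydroxy-5-methyl-2-oxo-2H-chromen-6-yl]-4-hydroxy-7-methoxy-5-methyl-2H-chromen-2-one
Conditions: NaH (10 equiv), (EtO)2CO, toluene, 110 °C; then 1 M HCl
Reagents that add atoms: diethyl carbonate, CCOC(=O)OCC
Why: Twofold Claisen-type ethoxycarbonylation of the methyl ketone enolates followed by lactonisation onto the ortho phenoxides is the standard conversion of 2-hydroxy-6-methylacetophenones into 4-hydroxy-5-methylcoumarins.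

Step 11
Reactants: 18 8-[7-(benzyloxy)-4-hydroxy-5-methyl-2-oxo-2H-chromen-6-yl]-4-hydroxy-7-methoxy-5-methyl-2H-chromen-2-one
Product: 19 8-[7-(benzyloxy)-4-methoxy-5-methyl-2-oxo-2H-chromen-6-yl]-4,7-dimethoxy-5-methyl-2H-chromen-2-one
Conditions: Me2SO4 (2.6 equiv), K2CO3, acetone, reflux
Reagents that add atoms: dimethyl sulfate, COS(=O)(=O)OC
Why: O-alkylation of both vinylogous acids with a hard electrophile favours the 4-methoxycoumarins over C3-methyl or 2-methoxychromone isomers, and the only phenol is still masked as its benzyl ether.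

Step 12
Reactants: 19 8-[7-(benzyloxy)-4-methoxy-5-methyl-2-oxo-2H-chromen-6-yl]-4,7-dimethoxy-5-methyl-2H-chromen-2-one
Product: 20 8-(7-hydroxy-4-methoxy-5-methyl-2-oxo-2H-chromen-6-yl)-4,7-dimethoxy-5-methyl-2H-chromen-2-one (target CNP0113839.0)
Conditions: H2 (1 atm), 10% Pd/C, EtOAc–MeOH, rt
Reagents that add atoms: none
Why: Catalytic hydrogenolysis cleaves the aryl benzyl ether, while the donor–acceptor C3=C4 bonds of 4-methoxycoumarins should not be reduced at one atmosphere and room temperature.

Compound list
1 | orcinol | Cc1cc(O)cc(O)c1 | starting material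
2 | 1,3-bis(benzyloxy)-5-methylbenzene | Cc1cc(OCc2ccccc2)cc(OCc2ccccc2)c1 | intermediate
3 | 1,5-bis(benzyloxy)-2-bromo-3-methylbenzene | Cc1cc(OCc2ccccc2)cc(OCc2ccccc2)c1Br | intermediate
4 | diethyl malonate | CCOC(=O)CC(=O)OCC | starting material
5 | diethyl 2-[2,4-bis(benzyloxy)-6-methylphenyl]propanedioate | CCOC(=O)C(C(=O)OCC)c1c(C)cc(OCc2ccccc2)cc1OCc1ccccc1 | intermediate
6 | 2-[2,4-bis(benzyloxy)-6-methylphenyl]propanedioic acid | OC(=O)C(C(=O)O)c1c(C)cc(OCc2ccccc2)cc1OCc1ccccc1 | intermediate
7 | acetylacetone | CC(=O)CC(C)=O | starting material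
8 | 2-[2,4-bis(benzyloxy)-6-methylphenyl]propanedioyl dichloride (not isolated) | O=C(Cl)C(C(=O)Cl)c1c(C)cc(OCc2ccccc2)cc1OCc1ccccc1 | intermediate
9 | 2-[2,4-bis(benzyloxy)-6-methylphenyl]-3-oxoprop-2-enoyl chloride, the (chlorocarbonyl)arylketene (not isolated) | O=C=C(C(=O)Cl)c1c(C)cc(OCc2ccccc2)cc1OCc1ccccc1 | intermediate
10 | 5-acetyl-3-[2,4-bis(benzyloxy)-6-methylphenyl]-4-hydroxy-6-methyl-2H-pyran-2-one | CC(=O)C1=C(C)OC(=O)C(c2c(OCc3ccccc3)cc(OCc3ccccc3)cc2C)=C1O | intermediate
11 | 5-acetyl-3-[2,4-bis(benzyloxy)-6-methylphenyl]-4-methoxy-6-methyl-2H-pyran-2-one | CC(=O)C1=C(C)OC(=O)C(c2c(OCc3ccccc3)cc(OCc3ccccc3)cc2C)=C1OC | intermediate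
12 | 1,1-dimethoxyethene | C=C(OC)OC | starting material
13 | 6-acetyl-4-[2,4-bis(benzyloxy)-6-methylphenyl]-5,8,8-trimethoxy-1-methyl-2-oxabicyclo[2.2.2]oct-5-en-3-one (racemic, one enantiomer drawn, bridgeheads tied by the bicycle; not isolated) | CC(=O)C1=C(OC)[C@]2(c3c(OCc4ccccc4)cc(OCc4ccccc4)cc3C)C(=O)O[C@@]1(C)CC2(OC)OC | intermediate
14 | 1-{5-[2,4-bis(benzyloxy)-6-methylphenyl]-4,4,6-trimethoxy-2-methylcyclohexa-1,5-dien-1-yl}ethanone (not isolated) | CC(=O)C1=C(C)CC(OC)(OC)C(c2c(OCc3ccccc3)cc(OCc3ccccc3)cc2C)=C1OC | intermediate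
15 | 1-{3-[2,4-bis(benzyloxy)-6-methylphenyl]-2,4-dimethoxy-6-methylphenyl}ethanone | CC(=O)c1c(C)cc(OC)c(-c2c(OCc3ccccc3)cc(OCc3ccccc3)cc2C)c1OC | intermediate
16 | 1-{3-[3-acetyl-4,6-bis(benzyloxy)-2-methylphenyl]-2,4-dimethoxy-6-methylphenyl}ethanone | CC(=O)c1c(C)cc(OC)c(-c2c(OCc3ccccc3)cc(OCc3ccccc3)c(C(C)=O)c2C)c1OC | intermediate
17 | 1-{3-[3-acetyl-6-(benzyloxy)-4-hydroxy-2-methylphenyl]-2-hydroxy-4-methoxy-6-methylphenyl}ethanone | CC(=O)c1c(C)cc(OC)c(-c2c(OCc3ccccc3)cc(O)c(C(C)=O)c2C)c1O | intermediate
18 | 8-[7-(benzyloxy)-4-hydroxy-5-methyl-2-oxo-2H-chromen-6-yl]-4-hydroxy-7-methoxy-5-methyl-2H-chromen-2-one | COc1cc(C)c2c(O)cc(=O)oc2c1-c1c(OCc3ccccc3)cc2oc(=O)cc(O)c2c1C | intermediate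
19 | 8-[7-(benzyloxy)-4-methoxy-5-methyl-2-oxo-2H-chromen-6-yl]-4,7-dimethoxy-5-methyl-2H-chromen-2-one | COc1cc(C)c2c(OC)cc(=O)oc2c1-c1c(OCc3ccccc3)cc2oc(=O)cc(OC)c2c1C | intermediate
20 | 8-(7-hydroxy-4-methoxy-5-methyl-2-oxo-2H-chromen-6-yl)-4,7-dimethoxy-5-methyl-2H-chromen-2-one (racemic axis) | COc1cc(C)c2c(OC)cc(=O)oc2c1-c1c(O)cc2oc(=O)cc(OC)c2c1C | target

Total step count: 12. Longest linear sequence: 12 steps (1 to 20).

Steps most likely to fail

Step 7. The bond to pyrone C3 has to form beside an aryl group with two ortho substituents. The 5-acetyl group is flanked on both sides and may twist out of conjugation, which makes the diene less electron-poor than simple acylpyrones. The cycloaddition may then be too slow to compete with oligomerisation of the ketene acetal or with its addition through the enone oxygen.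

The fallback sets out from bromide 3 and gives up the ring synthesis in favour of a cross-coupling. A Suzuki–Miyaura reaction of 3 with purchased 2,6-dimethoxy-4-methylphenylboronic acid (COc1cc(C)cc(OC)c1B(O)O), using Pd(OAc)2, SPhos and K3PO4 in toluene–water at 100 °C, should give 2',4'-bis(benzyloxy)-2,6-dimethoxy-4,6'-dimethylbiphenyl F1. Twofold acetylation of this biaryl with AcOH and (CF3CO)2O follows. One acetyl group should enter each ring, because the first one deactivates its own ring and the two free sites of ring A are equivalent. This rejoins the route at 16.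

Step 9. The lone benzyl ether at C7' may be lost, or the freed benzyl cation may migrate onto an aromatic ring, if any boron trichloride remains unchelated while the slower methyl cleavage in ring A is completed.

The fallback sets out from 16 and removes the need for selectivity in the cleavage. Excess BCl3 with pentamethylbenzene as cation trap (CH2Cl2, −78 to 0 °C) strips both benzyl ethers and the chelated methyl ether. This should give 1-[3-(3-acetyl-4,6-dihydroxy-2-methylphenyl)-2-hydroxy-4-methoxy-6-methylphenyl]ethanone F2. Two of its three phenols are locked in hydrogen bonds to acetyl groups. One equivalent of BnBr with K2CO3 in acetone should therefore alkylate only the free C7' hydroxyl, which rejoins the route at 17.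

Step 5. The free arylmalonic acid may decarboxylate before it is activated. Under HCl and heat the acid chloride may also attack the ortho benzyl ether, with loss of the benzyl group and closure to a lactone, before the diketone is added.

The fallback sets out from 2 and 7 and forms the aryl–C3 bond on a finished pyrone by Pinhey arylation. Direct plumbation of 2 with Pb(OAc)4 in CHCl3–AcOH, at the same site as the bromination, should give [2,4-bis(benzyloxy)-6-methylphenyl]lead triacetate F3. Separately, 7 and malonyl dichloride (O=C(Cl)CC(=O)Cl) should condense to 5-acetyl-4-hydroxy-6-methyl-2H-pyran-2-one F4. Ligand coupling of the two in CHCl3–pyridine at 60 °C tolerates aryl groups with two ortho substituents. It arylates the only free nucleophilic carbon, C3, and rejoins the route at 10.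

Further compounds
F1 | step 7 | 2',4'-bis(benzyloxy)-2,6-dimethoxy-4,6'-dimethyl-1,1'-biphenyl | COc1cc(C)cc(OC)c1-c1c(C)cc(OCc2ccccc2)cc1OCc1ccccc1
F2 | step 9 | 1-[3-(3-acetyl-4,6-dihydroxy-2-methylphenyl)-2-hydroxy-4-methoxy-6-methylphenyl]ethanone | CC(=O)c1c(C)cc(OC)c(-c2c(O)cc(O)c(C(C)=O)c2C)c1O
F3 | step 5 | [2,4-bis(benzyloxy)-6-methylphenyl]lead triacetate | CC(=O)O[Pb](OC(C)=O)(OC(C)=O)c1c(C)cc(OCc2ccccc2)cc1OCc1ccccc1
F4 | step 5 | 5-acetyl-4-hydroxy-6-methyl-2H-pyran-2-one | CC(=O)C1=C(C)OC(=O)C=C1O
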